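(The constants stand for no real mixture.)

The flasks are charged with starting material at 0.20 M and no product, so the first product has to come from the uncatalysed step before the product can feed itself.

| flask | starting material | temperature | time |
|---|---|---|---|
| maple | 0.20 M | 65 °C | 1.5 min |
| oak | 0.20 M | 35 °C | 1.5 min |
| cedar | 0.20 M | 5 °C | 1.5 min |

    starting material + product → 2 product (k1 = 0.11 M⁻¹ s⁻¹, Ea1 = 70.0 kJ mol⁻¹)
    starting material → product (k2 = 2.1 × 10⁻⁵ s⁻¹, Ea2 = 101 kJ mol⁻¹)
    starting material ⇌ dormant form (K3 = 0.56, k3 = 0.031 s⁻¹, Ea3 = 89.0 kJ mol⁻¹, ΔH3 = 31.0 kJ mol⁻¹)
    crystals ⇌ product, rate k4*(cs4 - [product]) while solid is left; crystals form when [product] > cs4 (cs4 = 0.18 M, k4 = 0.28 s⁻¹)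
    (constants at 35 °C)

- amounts and yields of product count crystals too
- given per volume of solution although it is solid: crystals
- at 35 °C the constants are as listed, elsewhere as the activation energies and enthalpies make them

- the best flask by amount of product, in percent of the starting material charged; "all alike" if 1.5 percentage points covers them all (maple / oak / cedar / all alike)
- amount of product at the end, in percent of the starting material charged, maple
- amount of product at the end, in percent of the starting material charged, oak
- amount of product at the end, in percent of the starting material charged, cedar

*What do you follow?* I follow x, the product as a fraction of the charge, crystals included as the question counts them, and I call the remainder, 1 − x, the pool.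

*Is the pool free to react?* In oak it is shared with the dormant form, a resting state of the starting material, and the relaxation half-life of 0.134 min is much shorter than the 1.5 min run, so I hold the balance K throughout and give the starting material the fraction (1 − x)/(1 + K).

*And the rate?* With a the first constant times the charge and b the second constant, dx/dt = (a·x + b)(1 − x)/(1 + K), which integrates in closed form. If s = b/a and r = a/(1 + K), and b is dropped beside a in the exponent, then E = s·exp(r·t) and x = (E − s)/(1 + E).

*Your one number?* It is the take-off time, and for oak s = 9.55 × 10⁻⁴, so τ = ln(1/s)/r, the time at which E reaches 1 and product stands at half of the charge, comes to 8.22 min. That is longer than the run, and with E = 0.00340 I get 0.243% for oak.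

*Maple?* Its constants give a = 0.248 s⁻¹, s = 0.00279 and K = 1.64, so τ is 1.04 min, shorter than the run. With E = 13.4 I commit to 93.0% and to maple as the best flask.

*Where does this break?* It breaks in cedar, where the dormant form relaxes with a half-life of 2.08 min, longer than the run, so the balance fails there. I then reckon cedar's product as what the uncatalysed step makes from the charge over the run, 0.00269%.

The forecast names maple, with 94% for maple against my 93.0%, 0.28% for oak against my 0.243%, and 0.0027% for cedar, saying of the two colder flasks that “the reaction stays in its induction period”.

The simulation gives maple, with 91.6% in maple, 0.276% in oak and 0% in cedar.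

Maple, with a take-off time of 1.04 min, ended with 91.6% product, while oak, with 8.22 min, still held 63.9% starting material at 1.50 min. A repeat of oak at 60 °C has a = 0.171 s⁻¹, s = 0.00237 and K = 1.39, so its take-off time is 1.41 min, shorter than the run. The closed form, with E = 1.48, puts its product at 59.6%. That flask ended with 60.4% product, 15.3% starting material and 24.3% dormant form.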